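**Retrosynthetic overview**
- The target is the (2S,3S)-trans dihydrobenzofuran. The last step is acidolysis of a MOM/vanillyl-ether-protected precursor, and the (E)-styryl arm at C6 comes from Ir C–H borylation followed by an oxidative Heck reaction.
- Key disconnection: the C2–C3 bond, made by Co(II)-metalloradical 1,5-HAT/radical substitution of a diaryldiazomethane derived from a 2,6-bis(vanillyloxy)benzophenone. This closes the dihydrofuran ring and sets the stereocentres.
- The benzophenone comes from carbonylative Suzuki coupling of a 2-iodoresorcinol bis(vanillyl ether), a 3,5-bis(MOMO)phenyl boronate and CO.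
- Both guaiacyl units come from catechol (via MOM-protected 4-bromoguaiacol, giving a benzyl alcohol and a styrene). Both resorcinol rings come from resorcinol (C2 iodination for one, C5 Ir-borylation for the other).
- Ring order: all four benzene rings are bought intact; the dihydrofuran is the only ring formed (step 12).

Assumption: the SMILES is read as (2S,3S)-trans; the Co-porphyrin antipode that gives 3S must be found by screening both enantiomers, and MeI, (CH2O)n, CO, vinyl-BF3K and N2H4 are treated as reagents.

**Step 1**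
Reactants: 1 catechol
Product: 2 guaiacol (2-methoxyphenol)
Conditions: MeI (1.0 equiv), K2CO3, acetone, reflux; distil
Reagents that add atoms: iodomethane, CI
Why: Williamson mono-O-methylation; statistical, and guaiacol is separated from veratrole and catechol by distillation/base extraction.

**Step 2**
Reactants: 2 guaiacol
Product: 3 4-bromo-2-methoxyphenol
Conditions: NBS (1.0 equiv), MeCN, 0 °C
Reagents that add atoms: N-bromosuccinimide, O=C1CCC(=O)N1Br
Why: Electrophilic aromatic bromination; the free OH is the stronger director, so Br enters para to OH.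

**Step 3**
Reactants: 3 4-bromo-2-methoxyphenol
Product: 4 4-bromo-2-methoxy-1-(methoxymethoxy)benzene
Conditions: MOMCl, i-Pr2NEt, CH2Cl2, 0 °C → rt
Reagents that add atoms: chloromethyl methyl ether, COCCl
Why: Phenol protection as a MOM acetal, stable to organolithium, Pd, Ir, hydrazine and radical conditions.

**Step 4**
Reactants: 4 aryl bromide
Product: 5 [3-methoxy-4-(methoxymethoxy)phenyl]methanol
Conditions: n-BuLi, THF, −78 °C; (CH2O)n, −78 °C → rt
Reagents that add atoms: paraformaldehyde, C=O
Why: Br–Li exchange (faster than MOM-directed ortho-lithiation at −78 °C), then hydroxymethylation of the aryllithium.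

**Step 5**
Reactants: 4 aryl bromide
Product: 6 4-ethenyl-2-methoxy-1-(methoxymethoxy)benzene
Conditions: CH2=CHBF3K, PdCl2(dppf) (2 mol%), Et3N, n-PrOH, 90 °C
Reagents that add atoms: potassium vinyltrifluoroborate, C=C[B-](F)(F)F.[K+]
Why: Suzuki–Miyaura vinylation (Molander conditions) of an electron-rich aryl bromide.

**Step 6**
Reactants: 7 resorcinol
Product: 8 1,3-bis(methoxymethoxy)benzene
Conditions: MOMCl, NaH, DMF, 0 °C → rt
Reagents that add atoms: chloromethyl methyl ether, COCCl
Why: Double phenol protection.

**Step 7**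
Reactants: 8 1,3-bis(methoxymethoxy)benzene
Product: 9 2-[3,5-bis(methoxymethoxy)phenyl]-4,4,5,5-tetramethyl-1,3,2-dioxaborolane
Conditions: [Ir(OMe)(cod)]2 (1 mol%), dtbpy (2 mol%), B2pin2, hexane, 60 °C
Reagents that add atoms: bis(pinacolato)diboron, CC1(C)OB(OC1(C)C)B1OC(C)(C)C(C)(C)O1
Why: Sterically controlled Ir-catalysed C–H borylation; C5–H is the only C–H without an ortho substituent.

**Step 8**
Reactants: 7 resorcinol
Product: 10 2-iodobenzene-1,3-diol
Conditions: I2, NaHCO3, H2O, 0 °C → rt
Reagents that add atoms: iodine, II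
Why: Known selective iodination of resorcinol at C2 (between the hydroxyls) under aqueous bicarbonate.

**Step 9**
Reactants: 10 2-iodoresorcinol; 5 benzyl alcohol (2.2 equiv)
Product: 11 2-iodo-1,3-bis{[3-methoxy-4-(methoxymethoxy)phenyl]methoxy}benzene
Conditions: PPh3, DIAD, THF, 0 °C → rt
Reagents that add atoms: none
Why: Double Mitsunobu etherification of an acidic o-iodophenol with a primary benzylic alcohol; the identical ethers keep the ring symmetric, so no differentiation of the two oxygens is needed.

**Step 10**
Reactants: 11 aryl iodide; 9 aryl boronate (1.5 equiv)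
Product: 12 {2,6-bis{[3-methoxy-4-(methoxymethoxy)phenyl]methoxy}phenyl}[3,5-bis(methoxymethoxy)phenyl]methanone
Conditions: CO (1 atm), PEPPSI-IPr (3 mol%), Cs2CO3, PhCl, 80 °C
Reagents that add atoms: carbon monoxide, [C-]#[O+]
Why: Carbonylative Suzuki–Miyaura coupling; with di-ortho-substituted aryl iodides, CO insertion outruns direct transmetalation, so the hindered diaryl ketone forms in preference to the biaryl.

**Step 11**
Reactants: 12 ketone
Product: 13 hydrazone of 12 (C=N–NH2)
Conditions: anhydrous N2H4 (20 equiv), AcOH (cat.), n-BuOH, 110 °C, Ar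
Reagents that add atoms: hydrazine, NN
Why: Forced condensation of a hindered 2,6-dialkoxybenzophenone with hydrazine; MOM and benzyl ethers are inert to it.

**Step 12 (key step; one flask, two stages)**
Reactants: 13 hydrazone
Product: 15 (2S,3S)-3-[3,5-bis(methoxymethoxy)phenyl]-2-[3-methoxy-4-(methoxymethoxy)phenyl]-4-{[3-methoxy-4-(methoxymethoxy)phenyl]methoxy}-2,3-dihydro-1-benzofuran, via the unisolated diaryldiazomethane 14
Conditions: MnO2, CH2Cl2, 0 °C → rt, dark, filter through Celite; then Co(II) D2-symmetric chiral amidoporphyrin (ChenPhyrin/HuPhyrin class, antipode giving 3S; 5 mol%), PhMe (0.01 M), 40 °C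
Reagents that add atoms: none
Why: Proposed new method: Co(II) traps diazo 14 with loss of N2 to give an α-Co(III)-diarylmethyl radical; this abstracts a benzylic hydrogen from either of the two homotopic ortho OCH2Ar groups by 1,5-HAT, and the resulting α-aryloxybenzyl radical closes by 5-exo-tet radical substitution at the Co-bound carbon, forming C2–C3 inside the chiral porphyrin pocket, which fixes the non-epimerisable C3 as S (any cis C2 epimer converges in step 15). The closest known reaction types are Co(II)-metalloradical enantioselective 1,5-C–H alkylation with in situ aryldiazomethanes (indolines and related five-membered rings) and Rh(II) donor/donor-carbene C–H insertion giving 2,3-diaryl-dihydrobenzofurans; the untested element is the use of a diaryl (ketone-derived) carbene radical.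

**Step 13**
Reactants: 15 dihydrobenzofuran
Product: 16 the 6-(4,4,5,5-tetramethyl-1,3,2-dioxaborolan-2-yl) derivative of 15, (2S,3S)
Conditions: [Ir(OMe)(cod)]2 (2.5 mol%), dtbpy (5 mol%), B2pin2 (1.2 equiv), THF, 80 °C
Reagents that add atoms: bis(pinacolato)diboron, CC1(C)OB(OC1(C)C)B1OC(C)(C)C(C)(C)O1
Why: Sterically controlled Ir C–H borylation; C6–H is the only arene C–H in 15 flanked by two hydrogens, and the neutral conditions leave both stereocentres untouched.

**Step 14**
Reactants: 16 aryl boronate; 6 styrene (2 equiv)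
Product: 17 (2S,3S)-3-[3,5-bis(methoxymethoxy)phenyl]-2-[3-methoxy-4-(methoxymethoxy)phenyl]-4-{[3-methoxy-4-(methoxymethoxy)phenyl]methoxy}-6-{(E)-2-[3-methoxy-4-(methoxymethoxy)phenyl]ethenyl}-2,3-dihydro-1-benzofuran
Conditions: Pd(OAc)2 (10 mol%), 2,9-dimethyl-1,10-phenanthroline (12 mol%), O2 (1 atm), Na2CO3, DMF, 50 °C
Reagents that add atoms: none
Why: Oxidative (boron) Heck reaction; transmetalation, syn-insertion into the styrene and syn-β-hydride elimination give the E-stilbene.

**Step 15**
Reactants: 17 protected precursor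
Product: 18 Bisisorhapontigenin B, (2S,3S)
Conditions: 2 M HCl, MeOH/THF (3:1), 1-dodecanethiol (20 equiv), 40 °C, dark, Ar
Reagents that add atoms: none
Why: Acidic methanolysis removes the five MOM acetals; the exocyclic 4-hydroxy-3-methoxybenzyl aryl ether then solvolyses by SN1, with the vanillyl cation and formaldehyde trapped by the thiol. Reversible ionisation and reclosure of the ring C2–O bond equilibrates C2 to the more stable trans isomer while C3 is untouched.

**Compound list**
1 | catechol | Oc1ccccc1O | starting material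
2 | guaiacol | COc1ccccc1O | intermediate
3 | 4-bromo-2-methoxyphenol | COc1cc(Br)ccc1O | intermediate
4 | 4-bromo-2-methoxy-1-(methoxymethoxy)benzene | COCOc1ccc(Br)cc1OC | intermediate
5 | [3-methoxy-4-(methoxymethoxy)phenyl]methanol | COCOc1ccc(CO)cc1OC | intermediate
6 | 4-ethenyl-2-methoxy-1-(methoxymethoxy)benzene | COCOc1ccc(C=C)cc1OC | intermediate
7 | resorcinol | Oc1cccc(O)c1 | starting material
8 | 1,3-bis(methoxymethoxy)benzene | COCOc1cccc(OCOC)c1 | intermediate
9 | 2-[3,5-bis(methoxymethoxy)phenyl]-4,4,5,5-tetramethyl-1,3,2-dioxaborolane | COCOc1cc(OCOC)cc(c1)B1OC(C)(C)C(C)(C)O1 | intermediate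
10 | 2-iodobenzene-1,3-diol | Oc1cccc(O)c1I | intermediate
11 | 2-iodo-1,3-bis{[3-methoxy-4-(methoxymethoxy)phenyl]methoxy}benzene | COCOc1ccc(COc2cccc(OCc3ccc(OCOC)c(OC)c3)c2I)cc1OC | intermediate
12 | {2,6-bis{[3-methoxy-4-(methoxymethoxy)phenyl]methoxy}phenyl}[3,5-bis(methoxymethoxy)phenyl]methanone | COCOc1ccc(COc2cccc(OCc3ccc(OCOC)c(OC)c3)c2C(=O)c2cc(OCOC)cc(OCOC)c2)cc1OC | intermediate
13 | hydrazone of 12 | COCOc1ccc(COc2cccc(OCc3ccc(OCOC)c(OC)c3)c2C(=NN)c2cc(OCOC)cc(OCOC)c2)cc1OC | intermediate
14 | 2-{diazo[3,5-bis(methoxymethoxy)phenyl]methyl}-1,3-bis{[3-methoxy-4-(methoxymethoxy)phenyl]methoxy}benzene (not isolated) | COCOc1ccc(COc2cccc(OCc3ccc(OCOC)c(OC)c3)c2C(=[N+]=[N-])c2cc(OCOC)cc(OCOC)c2)cc1OC | intermediate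
15 | (2S,3S)-3-[3,5-bis(methoxymethoxy)phenyl]-2-[3-methoxy-4-(methoxymethoxy)phenyl]-4-{[3-methoxy-4-(methoxymethoxy)phenyl]methoxy}-2,3-dihydro-1-benzofuran | c1cc(OCc2ccc(OCOC)c(OC)c2)c2c(c1)O[C@H](c1ccc(OCOC)c(OC)c1)[C@H]2c1cc(OCOC)cc(OCOC)c1 | intermediate
16 | 6-(pinacolboryl) derivative of 15, (2S,3S) | CC1(C)OB(OC1(C)C)c1cc(OCc2ccc(OCOC)c(OC)c2)c2c(c1)O[C@H](c1ccc(OCOC)c(OC)c1)[C@H]2c1cc(OCOC)cc(OCOC)c1 | intermediate
17 | 6-{(E)-2-[3-methoxy-4-(methoxymethoxy)phenyl]ethenyl} derivative of 15, (2S,3S) | COCOc1ccc(/C=C/c2cc(OCc3ccc(OCOC)c(OC)c3)c3c(c2)O[C@H](c2ccc(OCOC)c(OC)c2)[C@H]3c2cc(OCOC)cc(OCOC)c2)cc1OC | intermediate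
18 | Bisisorhapontigenin B: 5-[(2S,3S)-4-hydroxy-2-(4-hydroxy-3-methoxyphenyl)-6-[(E)-2-(4-hydroxy-3-methoxyphenyl)ethenyl]-2,3-dihydro-1-benzofuran-3-yl]benzene-1,3-diol | COc1cc(/C=C/c2cc(O)c3c(c2)O[C@H](c2ccc(O)c(OC)c2)[C@H]3c2cc(O)cc(O)c2)ccc1O | target

**Totals**
Total steps: 15 (step 12 is a two-stage, one-flask operation counted once).
Longest linear sequence: 11 (steps 1–4, 9–15).

**Three steps most likely to fail**
1. Step 12 (metalloradical cyclisation). The diaryl Co-carbene radical may be too stabilised or hindered for HAT/substitution, or may give azine, and enantioselectivity is unproven. Fallback: treat the same diazo 14 by closed-shell Rh(II) donor/donor-carbene C–H insertion with a chiral carboxylate catalyst (Rh2(PTAD)4 type). This is expected to be cis-selective, with the cis isomer converged to trans in step 15.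
2. Step 11 (hydrazone of a di-ortho-alkoxy benzophenone). Condensation may stall. Fallback: bypass the ketone. Convert 9 to 3,5-bis(MOMO)benzonitrile (Cu-mediated cyanation), add the aryl-Mg reagent from 11 (i-PrMgCl·LiCl exchange) to give the N–H ketimine, and transiminate with hydrazine at room temperature.
3. Step 15 (global acidolysis). The vanillyl cation or formaldehyde may alkylate the resorcinol rings, or the stilbene may react under acid. Fallback: change the protecting-group architecture by desymmetrising 10 (mono-MOM, then a single Mitsunobu with 5; one extra step). The C4 oxygen then carries MOM, no benzylic cation is released, and a mild MOM removal suffices.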